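Everything rests on cutting the aryl ether bond O1′–C2′ of the dihydrobenzofuran (ring B). C2′ bears ring C and the ring oxygen and adjoins C3′, which bears ring A and the CH2O group, so the opened ring is a 1,2-diarylpropane-1,3-diol with an ortho phenol, the product type of an Evans syn-aldol reaction. One Mitsunobu cycloetherification forms O1′–C2′, closes ring B (5-exo-tet) and inverts C2′, converting the syn diol into the cis-2,3-disubstituted ring of the target. The precursor 15 is that (1S,2R)-diol with the primary hydroxyl silylated, the ring C para oxygen pivaloylated and the aldehyde masked as a dioxolane.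

Key step: step 11

Labels: ring A is the benzene ring of the dihydrobenzofuran; ring B is its oxygen ring (O1′, C2′, C3′); ring C is the aryl group on C2′; ring D is the aryl ring of the benzyl group; ring E is the tetrahydrofuran (O1, C2 bonded to ring A, C3 bearing C9H2O, C4 bearing OH and the benzyl group, C5H2).

Assumption: the magnesium-catalysed anti-aldol reaction of step 14 is taken to run through the chelated Z-enolate with the aldehyde entering anti to the 4-benzyl group (the sense known from imide alkylations); if the sense were opposite, the same step would use the imide made from 6 instead of 20.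

Step 1
Reactants: 1 5-bromovanillin
Product: 2 4-(benzyloxy)-3-bromo-5-methoxybenzaldehyde
Conditions: BnBr, K2CO3, DMF, 60 °C
Reagents that add atoms: benzyl bromide, BrCc1ccccc1
Why: Williamson etherification of the acidic phenol should be clean, and the benzyl ether is chosen because neutral hydrogenolysis can later remove it beside a pivalate, a silyl ether and an acetal.

Step 2
Reactants: 2 4-(benzyloxy)-3-bromo-5-methoxybenzaldehyde
Product: 3 2-[4-(benzyloxy)-3-bromo-5-methoxyphenyl]-1,3-dioxolane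
Conditions: ethylene glycol, p-TsOH (cat.), toluene, reflux, Dean–Stark
Reagents that add atoms: ethylene glycol, OCCO
Why: Acid-catalysed acetalisation with azeotropic removal of water masks the aldehyde against the zinc enolate, the boron enolate and the hydride used later.

Step 3
Reactants: 3 2-[4-(benzyloxy)-3-bromo-5-methoxyphenyl]-1,3-dioxolane
Product: 4 ethyl 2-[2-(benzyloxy)-5-(1,3-dioxolan-2-yl)-3-methoxyphenyl]acetate
Conditions: BrZnCH2CO2Et (commercial THF solution), Pd2(dba)3 (cat.), XPhos (cat.), THF, 60 °C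
Reagents that add atoms: (2-ethoxy-2-oxoethyl)zinc bromide, CCOC(=O)C[Zn]Br
Why: Palladium-catalysed Negishi-type α-arylation of a Reformatsky reagent with an aryl bromide installs the acetic ester under nearly neutral conditions that the acetal and the benzyl ether tolerate.

Step 4
Reactants: 4 ethyl 2-[2-(benzyloxy)-5-(1,3-dioxolan-2-yl)-3-methoxyphenyl]acetate
Product: 5 2-[2-(benzyloxy)-5-(1,3-dioxolan-2-yl)-3-methoxyphenyl]acetic acid
Conditions: LiOH, THF/H2O, rt; then cold 1 M HCl to pH 4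
Reagents that add atoms: lithium hydroxide (hydroxide oxygen), [Li+].[OH-]
Why: Ester saponification is routine, and acidification only to pH 4 in the cold should keep the dioxolane.

Step 5
Reactants: 5 2-[2-(benzyloxy)-5-(1,3-dioxolan-2-yl)-3-methoxyphenyl]acetic acid; 6 (S)-4-benzyloxazolidin-2-one
Product: 8 (S)-4-benzyl-3-{2-[2-(benzyloxy)-5-(1,3-dioxolan-2-yl)-3-methoxyphenyl]acetyl}oxazolidin-2-one, via mixed pivalic anhydride 7 (not isolated)
Conditions: PivCl, Et3N, THF, −20 °C; then 6, LiCl, −20 °C to rt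
Reagents that add atoms: none
Why: N-Acylation of the oxazolidinone through the mixed pivalic anhydride with LiCl activation is the standard mild entry to an N-acyl imide and needs no strong base near the acetal.

Step 6
Reactants: 9 vanillin
Product: 10 4-formyl-2-methoxyphenyl pivalate
Conditions: PivCl, Et3N, DMAP (cat.), CH2Cl2, 0 °C to rt
Reagents that add atoms: pivaloyl chloride, CC(C)(C)C(=O)Cl
Why: Acylation of the phenol gives a hindered aryl ester that survives the later steps and makes ring C a poor donor toward a benzylic cation.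

Step 7
Reactants: 8 (S)-4-benzyl-3-{2-[2-(benzyloxy)-5-(1,3-dioxolan-2-yl)-3-methoxyphenyl]acetyl}oxazolidin-2-one; 10 4-formyl-2-methoxyphenyl pivalate
Product: 12 (4S)-4-benzyl-3-{(2S,3S)-2-[2-(benzyloxy)-5-(1,3-dioxolan-2-yl)-3-methoxyphenyl]-3-hydroxy-3-[3-methoxy-4-(pivaloyloxy)phenyl]propanoyl}oxazolidin-2-one, via Z-dibutylboron enolate 11 (not isolated)
Conditions: n-Bu2BOTf, i-Pr2NEt, CH2Cl2, −78 to 0 °C; then 10, −78 to 0 °C; then pH 7 buffer, MeOH, 30% H2O2, 0 °C
Reagents that add atoms: none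
Why: Evans syn-aldol reaction, in which the Z-boron enolate reacts through a closed chair (Zimmerman–Traxler) transition state with the auxiliary carbonyl turned away, so that the (S)-benzyl group shields one enolate face and sets the future C3′ (2S) and C2′ (3S) in the syn relationship.

Step 8
Reactants: 12 syn-aldol adduct
Product: 13 4-{(1S,2R)-2-[2-(benzyloxy)-5-(1,3-dioxolan-2-yl)-3-methoxyphenyl]-1,3-dihydroxypropyl}-2-methoxyphenyl pivalate
Conditions: LiBH4, MeOH (2 equiv), THF, 0 °C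
Reagents that add atoms: none
Why: Reductive cleavage of the N-acyl oxazolidinone by LiBH4 gives the primary alcohol and returns the auxiliary, while the hindered aryl pivalate and the acetal should survive at 0 °C.

Step 9
Reactants: 13 (1S,2R)-1,3-diol
Product: 14 4-{(1S,2R)-2-[2-(benzyloxy)-5-(1,3-dioxolan-2-yl)-3-methoxyphenyl]-3-[(tert-butyldimethylsilyl)oxy]-1-hydroxypropyl}-2-methoxyphenyl pivalate
Conditions: TBSCl, imidazole, CH2Cl2, 0 °C
Reagents that add atoms: tert-butyldimethylsilyl chloride, CC(C)(C)[Si](C)(C)Cl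
Why: Silylation is selective for the primary over the hindered secondary benzylic hydroxyl, and a silyl ether blocks cyclisation at the primary carbon without offering the anchimeric assistance an ester could give.

Step 10
Reactants: 14 primary silyl ether
Product: 15 4-{(1S,2R)-3-[(tert-butyldimethylsilyl)oxy]-2-[5-(1,3-dioxolan-2-yl)-2-hydroxy-3-methoxyphenyl]-1-hydroxypropyl}-2-methoxyphenyl pivalate
Conditions: H2 (1 atm), 10% Pd/C, EtOAc, rt
Reagents that add atoms: none
Why: Hydrogenolysis of the aryl benzyl ether is fast under neutral conditions that should leave the electron-poor benzylic alcohol, the acetal, the pivalate and the silyl ether intact.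

Step 11
Reactants: 15 syn-diol phenol
Product: 17 4-[(2R,3R)-3-{[(tert-butyldimethylsilyl)oxy]methyl}-5-(1,3-dioxolan-2-yl)-7-methoxy-2,3-dihydrobenzofuran-2-yl]-2-methoxyphenyl pivalate, via oxyphosphonium phenoxide 16 (not isolated)
Conditions: PPh3, DIAD, toluene, 0 °C to rt
Reagents that add atoms: none
Why: PPh3 and DIAD form the betaine, which deprotonates the ring A phenol and passes phosphorus to the only free alcohol, the benzylic hydroxyl on the future C2′, giving oxyphosphonium phenoxide 16, whose phenoxide then displaces Ph3P=O from the rear. The closest known reaction type is the intramolecular Mitsunobu etherification of a phenol with a secondary benzylic alcohol. Ring B closes in the 5-exo-tet mode through the new O1′–C2′ bond. C2′ is the one new stereocentre of the ring and is set by SN2 inversion of the carbinol carbon (1S in 15, 2R in 17) relative to the untouched C3′ from the aldol step, which places ring C and the C3′ CH2OTBS group cis. The step needs substitution to outrun ionisation of the benzylic oxyphosphonium ion, which would leak to the trans ring; the para pivaloyloxy group of ring C is a poor cation stabiliser, and toluene at low temperature disfavours ion pairs. Chemoselectivity is secured because the primary hydroxyl is silylated, so no closure at the C3′ CH2 carbon can compete.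

Step 12
Reactants: 17 cis-dihydrobenzofuran dioxolane
Product: 18 4-[(2R,3R)-3-{[(tert-butyldimethylsilyl)oxy]methyl}-5-formyl-7-methoxy-2,3-dihydrobenzofuran-2-yl]-2-methoxyphenyl pivalate
Conditions: PPTS (cat.), acetone/H2O (10:1), rt
Reagents that add atoms: water, O
Why: Acid-catalysed acetal hydrolysis of an electron-rich aryl dioxolane is fast, and PPTS at room temperature is too weak to cleave the primary silyl ether or to ionise C2′.

Step 13
Reactants: 19 4-tert-butoxy-4-oxobutanoic acid; 20 (R)-4-benzyloxazolidin-2-one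
Product: 22 tert-butyl 4-[(4R)-4-benzyl-2-oxooxazolidin-3-yl]-4-oxobutanoate, via mixed pivalic anhydride 21 (not isolated)
Conditions: PivCl, Et3N, THF, −20 °C; then 20, LiCl, −20 °C to rt
Reagents that add atoms: none
Why: The same mixed-anhydride N-acylation as in step 5 gives the succinyl imide, and the tert-butyl ester is inert to it.

Step 14
Reactants: 18 dihydrobenzofuran aldehyde; 22 (R)-succinyl imide
Product: 24 tert-butyl (3S,4R)-3-[(4R)-4-benzyl-2-oxooxazolidine-3-carbonyl]-4-hydroxy-4-(Ar)butanoate (Ar = the 2,3-dihydrobenzofuran-5-yl group of 18), via trimethylsilyl ether 23 (not isolated)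
Conditions: MgCl2 (0.2 equiv), Et3N, TMSCl, EtOAc, rt; then citric acid, MeOH, rt
Reagents that add atoms: none
Why: Magnesium halide-catalysed anti-aldol reaction of an N-acyl oxazolidinone with an aromatic aldehyde, in which soft enolisation gives the chelated Z-magnesium enolate, the aldehyde adds anti to the (R)-benzyl group through a boat-like transition state and silylation of the aldolate releases the catalyst, should set C3 and C2 of ring E in the anti relationship before mild methanolysis frees the C2 hydroxyl.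

Step 15
Reactants: 24 anti-aldol adduct
Product: 25 tert-butyl (3R,4R)-4-hydroxy-3-(hydroxymethyl)-4-(Ar)butanoate
Conditions: LiBH4, MeOH (2 equiv), THF, 0 °C
Reagents that add atoms: none
Why: Reductive removal of the auxiliary gives the C9 alcohol, and the tert-butyl ester is too hindered to be reduced or to lactonise with the new primary hydroxyl under these conditions.

Step 16
Reactants: 25 (3R,4R)-diol ester
Product: 26 tert-butyl (3R,4R)-3-{[(tert-butyldiphenylsilyl)oxy]methyl}-4-hydroxy-4-(Ar)butanoate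
Conditions: TBDPSCl, imidazole, CH2Cl2, 0 °C to rt
Reagents that add atoms: tert-butyldiphenylsilyl chloride, CC(C)(C)[Si](Cl)(c1ccccc1)c1ccccc1
Why: The bulky silyl chloride reacts only at the primary C9 hydroxyl, which leaves the C2 hydroxyl as the single nucleophile for lactonisation and gives an ether that resists 1,3-silyl migration.

Step 17
Reactants: 26 C9 silyl ether
Product: 27 (4R,5R)-4-{[(tert-butyldiphenylsilyl)oxy]methyl}-5-(Ar)dihydrofuran-2(3H)-one (cis)
Conditions: LiN(SiMe3)2 (1.05 equiv), THF, −78 °C to rt; then aq. NH4Cl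
Reagents that add atoms: none
Why: Intramolecular transesterification, in which the C2 lithium alkoxide attacks the tert-butyl ester (5-exo-trig) with retention at C2, turns the anti-aldol relationship into the cis-4,5-disubstituted lactone without any acid that could ionise the benzylic C2–O bond.

Step 18
Reactants: 10 4-formyl-2-methoxyphenyl pivalate
Product: 28 4-(hydroxymethyl)-2-methoxyphenyl pivalate
Conditions: NaBH4, THF/EtOH, 0 °C
Reagents that add atoms: none
Why: Borohydride reduction of the aldehyde is chemoselective beside the hindered aryl ester.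

Step 19
Reactants: 28 4-(hydroxymethyl)-2-methoxyphenyl pivalate
Product: 29 4-(bromomethyl)-2-methoxyphenyl pivalate
Conditions: CBr4, PPh3, CH2Cl2, 0 °C
Reagents that add atoms: carbon tetrabromide, BrC(Br)(Br)Br
Why: Appel bromination converts the benzylic alcohol into the bromide under neutral conditions, and the para acyloxy group keeps this benzylic bromide stable enough to handle.

Step 20
Reactants: 27 cis-lactone; 29 4-(bromomethyl)-2-methoxyphenyl pivalate
Product: 31 (3S,4R,5R)-3-[3-methoxy-4-(pivaloyloxy)benzyl]-4-{[(tert-butyldiphenylsilyl)oxy]methyl}-5-(Ar)dihydrofuran-2(3H)-one, via lithium enolate 30 (not isolated)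
Conditions: LiN(SiMe3)2, THF, −78 °C; then 29, −78 to −30 °C
Reagents that add atoms: none
Why: Lactone enolate alkylation with a reactive benzylic bromide should occur anti to the C3 substituent, and the configuration formed at C4 is of no consequence because C4 becomes trigonal two steps later.

Step 21
Reactants: 31 α-benzyl lactone
Product: 32 (3S,4R,5R)-3-[3-methoxy-4-(pivaloyloxy)benzyl]-4-{[(tert-butyldiphenylsilyl)oxy]methyl}-5-(Ar)tetrahydrofuran-2-ol (both anomers)
Conditions: i-Bu2AlH (1.1 equiv), CH2Cl2, −78 °C; then aq. potassium sodium tartrate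
Reagents that add atoms: none
Why: Partial reduction of a γ-lactone to the lactol at −78 °C is standard, since the tetrahedral aluminium intermediate resists further reduction and the hindered aryl pivalates react more slowly than the lactone.

Step 22
Reactants: 32 lactol
Product: 34 (2R,3R)-4-[3-methoxy-4-(pivaloyloxy)benzyl]-3-{[(tert-butyldiphenylsilyl)oxy]methyl}-2-(Ar)-2,3-dihydrofuran, via anomeric mesylate 33 (not isolated)
Conditions: MsCl, Et3N (excess), CH2Cl2, −40 °C to reflux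
Reagents that add atoms: none
Why: Lactol dehydration through the anomeric sulfonate and base-induced loss of the C4 proton (glycal-type elimination) gives the cyclic enol ether, and the trisubstituted C4=C5 bond is the only alkene that can form.

Step 23
Reactants: 34 cyclic enol ether
Product: 36 (2R,3R,4S)-4-hydroxy-4-[3-methoxy-4-(pivaloyloxy)benzyl]-3-{[(tert-butyldiphenylsilyl)oxy]methyl}-2-(Ar)tetrahydrofuran (fully protected target), via C4 alkylborane 35 (not isolated)
Conditions: BH3·THF, THF, 0 °C to rt; then NaBO3·4H2O, H2O, rt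
Reagents that add atoms: sodium perborate, [Na+].[O-]OB=O
Why: Hydroboration–oxidation of a cyclic enol ether places boron on C4, the carbon β to the ring oxygen, from the face opposite the cis C2 aryl and C3 silyloxymethyl groups, and oxidation with retention should give the tertiary C4 alcohol (4S) trans to the C3 substituent with the benzyl group cis to it.

Step 24
Reactants: 36 fully protected target
Product: 38 CNP0284796.1 (target), via bis-pivalate triol 37 (not isolated)
Conditions: TBAF, THF, 0 °C to rt; then K2CO3, MeOH, rt; then aq. NH4Cl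
Reagents that add atoms: none
Why: Fluoride-induced desilylation followed by methanolysis of the two aryl pivalates removes all protecting groups under mild basic conditions, avoiding any acid that could epimerise the cis-configured benzylic ether carbons C2 and C2′.

Compound list
1 | 5-bromovanillin (3-bromo-4-hydroxy-5-methoxybenzaldehyde) | COc1cc(C=O)cc(Br)c1O | starting material
2 | 4-(benzyloxy)-3-bromo-5-methoxybenzaldehyde | COc1cc(C=O)cc(Br)c1OCc1ccccc1 | intermediate
3 | 2-[4-(benzyloxy)-3-bromo-5-methoxyphenyl]-1,3-dioxolane | COc1cc(C2OCCO2)cc(Br)c1OCc1ccccc1 | intermediate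
4 | ethyl 2-[2-(benzyloxy)-5-(1,3-dioxolan-2-yl)-3-methoxyphenyl]acetate | CCOC(=O)Cc1cc(C2OCCO2)cc(OC)c1OCc1ccccc1 | intermediate
5 | 2-[2-(benzyloxy)-5-(1,3-dioxolan-2-yl)-3-methoxyphenyl]acetic acid | OC(=O)Cc1cc(C2OCCO2)cc(OC)c1OCc1ccccc1 | intermediate
6 | (S)-4-benzyloxazolidin-2-one | O=C1N[C@@H](Cc2ccccc2)CO1 | starting material
7 | mixed anhydride of 5 with pivalic acid (not isolated) | CC(C)(C)C(=O)OC(=O)Cc1cc(C2OCCO2)cc(OC)c1OCc1ccccc1 | intermediate
8 | (S)-4-benzyl-3-{2-[2-(benzyloxy)-5-(1,3-dioxolan-2-yl)-3-methoxyphenyl]acetyl}oxazolidin-2-one | O=C(Cc1cc(C2OCCO2)cc(OC)c1OCc1ccccc1)N1[C@@H](Cc2ccccc2)COC1=O | intermediate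
9 | vanillin | COc1cc(C=O)ccc1O | starting material
10 | 4-formyl-2-methoxyphenyl pivalate | COc1cc(C=O)ccc1OC(=O)C(C)(C)C | intermediate
11 | Z-dibutylboron enolate of 8 (not isolated) | CCCCB(CCCC)O/C(N1[C@@H](Cc2ccccc2)COC1=O)=C\c1cc(C2OCCO2)cc(OC)c1OCc1ccccc1 | intermediate
12 | (4S)-4-benzyl-3-{(2S,3S)-2-[2-(benzyloxy)-5-(1,3-dioxolan-2-yl)-3-methoxyphenyl]-3-hydroxy-3-[3-methoxy-4-(pivaloyloxy)phenyl]propanoyl}oxazolidin-2-one | O1CCOC1c1cc(OC)c(OCc2ccccc2)c(c1)[C@H](C(=O)N1[C@@H](Cc2ccccc2)COC1=O)[C@H](O)c1ccc(OC(=O)C(C)(C)C)c(OC)c1 | intermediate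
13 | 4-{(1S,2R)-2-[2-(benzyloxy)-5-(1,3-dioxolan-2-yl)-3-methoxyphenyl]-1,3-dihydroxypropyl}-2-methoxyphenyl pivalate | O1CCOC1c1cc(OC)c(OCc2ccccc2)c(c1)[C@H](CO)[C@H](O)c1ccc(OC(=O)C(C)(C)C)c(OC)c1 | intermediate
14 | 4-{(1S,2R)-2-[2-(benzyloxy)-5-(1,3-dioxolan-2-yl)-3-methoxyphenyl]-3-[(tert-butyldimethylsilyl)oxy]-1-hydroxypropyl}-2-methoxyphenyl pivalate | O1CCOC1c1cc(OC)c(OCc2ccccc2)c(c1)[C@H](CO[Si](C)(C)C(C)(C)C)[C@H](O)c1ccc(OC(=O)C(C)(C)C)c(OC)c1 | intermediate
15 | 4-{(1S,2R)-3-[(tert-butyldimethylsilyl)oxy]-2-[5-(1,3-dioxolan-2-yl)-2-hydroxy-3-methoxyphenyl]-1-hydroxypropyl}-2-methoxyphenyl pivalate (key-step precursor) | O1CCOC1c1cc(OC)c(O)c(c1)[C@H](CO[Si](C)(C)C(C)(C)C)[C@H](O)c1ccc(OC(=O)C(C)(C)C)c(OC)c1 | intermediate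
16 | oxytriphenylphosphonium phenoxide zwitterion of 15 (not isolated) | O1CCOC1c1cc(OC)c([O-])c(c1)[C@H](CO[Si](C)(C)C(C)(C)C)[C@H](O[P+](c1ccccc1)(c1ccccc1)c1ccccc1)c1ccc(OC(=O)C(C)(C)C)c(OC)c1 | intermediate
17 | 4-[(2R,3R)-3-{[(tert-butyldimethylsilyl)oxy]methyl}-5-(1,3-dioxolan-2-yl)-7-methoxy-2,3-dihydrobenzofuran-2-yl]-2-methoxyphenyl pivalate (key-step product, cis) | O1CCOC1c1cc(OC)c2c(c1)[C@H](CO[Si](C)(C)C(C)(C)C)[C@H](c1ccc(OC(=O)C(C)(C)C)c(OC)c1)O2 | intermediate
18 | 4-[(2R,3R)-3-{[(tert-butyldimethylsilyl)oxy]methyl}-5-formyl-7-methoxy-2,3-dihydrobenzofuran-2-yl]-2-methoxyphenyl pivalate | O=Cc1cc(OC)c2c(c1)[C@H](CO[Si](C)(C)C(C)(C)C)[C@H](c1ccc(OC(=O)C(C)(C)C)c(OC)c1)O2 | intermediate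
19 | 4-tert-butoxy-4-oxobutanoic acid (mono-tert-butyl succinate) | CC(C)(C)OC(=O)CCC(=O)O | starting material
20 | (R)-4-benzyloxazolidin-2-one | O=C1N[C@H](Cc2ccccc2)CO1 | starting material
21 | mixed anhydride of 19 with pivalic acid (not isolated) | CC(C)(C)OC(=O)CCC(=O)OC(=O)C(C)(C)C | intermediate
22 | tert-butyl 4-[(4R)-4-benzyl-2-oxooxazolidin-3-yl]-4-oxobutanoate | CC(C)(C)OC(=O)CCC(=O)N1[C@H](Cc2ccccc2)COC1=O | intermediate
23 | O-trimethylsilyl ether of 24 (not isolated) | O=C(N1[C@H](Cc2ccccc2)COC1=O)[C@@H](CC(=O)OC(C)(C)C)[C@@H](O[Si](C)(C)C)c1cc(OC)c2c(c1)[C@H](CO[Si](C)(C)C(C)(C)C)[C@H](c1ccc(OC(=O)C(C)(C)C)c(OC)c1)O2 | intermediate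
24 | tert-butyl (3S,4R)-3-[(4R)-4-benzyl-2-oxooxazolidine-3-carbonyl]-4-hydroxy-4-(Ar)butanoate, Ar = dihydrobenzofuran-5-yl group of 18 (anti-aldol adduct) | O=C(N1[C@H](Cc2ccccc2)COC1=O)[C@@H](CC(=O)OC(C)(C)C)[C@@H](O)c1cc(OC)c2c(c1)[C@H](CO[Si](C)(C)C(C)(C)C)[C@H](c1ccc(OC(=O)C(C)(C)C)c(OC)c1)O2 | intermediate
25 | tert-butyl (3R,4R)-4-hydroxy-3-(hydroxymethyl)-4-(Ar)butanoate | OC[C@@H](CC(=O)OC(C)(C)C)[C@@H](O)c1cc(OC)c2c(c1)[C@H](CO[Si](C)(C)C(C)(C)C)[C@H](c1ccc(OC(=O)C(C)(C)C)c(OC)c1)O2 | intermediate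
26 | tert-butyl (3R,4R)-3-{[(tert-butyldiphenylsilyl)oxy]methyl}-4-hydroxy-4-(Ar)butanoate | CC(C)(C)[Si](c1ccccc1)(c1ccccc1)OC[C@@H](CC(=O)OC(C)(C)C)[C@@H](O)c1cc(OC)c2c(c1)[C@H](CO[Si](C)(C)C(C)(C)C)[C@H](c1ccc(OC(=O)C(C)(C)C)c(OC)c1)O2 | intermediate
27 | (4R,5R)-4-{[(tert-butyldiphenylsilyl)oxy]methyl}-5-(Ar)dihydrofuran-2(3H)-one (cis-lactone) | O=C1C[C@H](CO[Si](c2ccccc2)(c2ccccc2)C(C)(C)C)[C@H](c2cc(OC)c3c(c2)[C@H](CO[Si](C)(C)C(C)(C)C)[C@H](c2ccc(OC(=O)C(C)(C)C)c(OC)c2)O3)O1 | intermediate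
28 | 4-(hydroxymethyl)-2-methoxyphenyl pivalate | COc1cc(CO)ccc1OC(=O)C(C)(C)C | intermediate
29 | 4-(bromomethyl)-2-methoxyphenyl pivalate | COc1cc(CBr)ccc1OC(=O)C(C)(C)C | intermediate
30 | lithium enolate of 27 (not isolated) | [Li]OC1=C[C@H](CO[Si](c2ccccc2)(c2ccccc2)C(C)(C)C)[C@H](c2cc(OC)c3c(c2)[C@H](CO[Si](C)(C)C(C)(C)C)[C@H](c2ccc(OC(=O)C(C)(C)C)c(OC)c2)O3)O1 | intermediate
31 | (3S,4R,5R)-3-[3-methoxy-4-(pivaloyloxy)benzyl]-4-{[(tert-butyldiphenylsilyl)oxy]methyl}-5-(Ar)dihydrofuran-2(3H)-one | O=C1[C@@H](Cc2ccc(OC(=O)C(C)(C)C)c(OC)c2)[C@H](CO[Si](c2ccccc2)(c2ccccc2)C(C)(C)C)[C@H](c2cc(OC)c3c(c2)[C@H](CO[Si](C)(C)C(C)(C)C)[C@H](c2ccc(OC(=O)C(C)(C)C)c(OC)c2)O3)O1 | intermediate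
32 | lactol of 31, (3S,4R,5R)-tetrahydrofuran-2-ol, both anomers | OC1[C@@H](Cc2ccc(OC(=O)C(C)(C)C)c(OC)c2)[C@H](CO[Si](c2ccccc2)(c2ccccc2)C(C)(C)C)[C@H](c2cc(OC)c3c(c2)[C@H](CO[Si](C)(C)C(C)(C)C)[C@H](c2ccc(OC(=O)C(C)(C)C)c(OC)c2)O3)O1 | intermediate
33 | anomeric mesylate of 32 (not isolated) | CS(=O)(=O)OC1[C@@H](Cc2ccc(OC(=O)C(C)(C)C)c(OC)c2)[C@H](CO[Si](c2ccccc2)(c2ccccc2)C(C)(C)C)[C@H](c2cc(OC)c3c(c2)[C@H](CO[Si](C)(C)C(C)(C)C)[C@H](c2ccc(OC(=O)C(C)(C)C)c(OC)c2)O3)O1 | intermediate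
34 | (2R,3R)-4-[3-methoxy-4-(pivaloyloxy)benzyl]-3-{[(tert-butyldiphenylsilyl)oxy]methyl}-2-(Ar)-2,3-dihydrofuran | C1=C(Cc2ccc(OC(=O)C(C)(C)C)c(OC)c2)[C@H](CO[Si](c2ccccc2)(c2ccccc2)C(C)(C)C)[C@H](c2cc(OC)c3c(c2)[C@H](CO[Si](C)(C)C(C)(C)C)[C@H](c2ccc(OC(=O)C(C)(C)C)c(OC)c2)O3)O1 | intermediate
35 | C4 alkylborane from 34, boron trans to the C3 substituent (not isolated) | C1[C@]([BH2])(Cc2ccc(OC(=O)C(C)(C)C)c(OC)c2)[C@H](CO[Si](c2ccccc2)(c2ccccc2)C(C)(C)C)[C@H](c2cc(OC)c3c(c2)[C@H](CO[Si](C)(C)C(C)(C)C)[C@H](c2ccc(OC(=O)C(C)(C)C)c(OC)c2)O3)O1 | intermediate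
36 | (2R,3R,4S)-4-hydroxy-4-[3-methoxy-4-(pivaloyloxy)benzyl]-3-{[(tert-butyldiphenylsilyl)oxy]methyl}-2-(Ar)tetrahydrofuran (fully protected target) | COc1cc(C[C@@]2(O)CO[C@@H](c3cc(OC)c4c(c3)[C@H](CO[Si](C)(C)C(C)(C)C)[C@H](c3ccc(OC(=O)C(C)(C)C)c(OC)c3)O4)[C@H]2CO[Si](c3ccccc3)(c3ccccc3)C(C)(C)C)ccc1OC(=O)C(C)(C)C | intermediate
37 | bis-pivalate triol, 36 without both silyl groups (not isolated) | COc1cc(C[C@@]2(O)CO[C@@H](c3cc(OC)c4c(c3)[C@H](CO)[C@H](c3ccc(OC(=O)C(C)(C)C)c(OC)c3)O4)[C@H]2CO)ccc1OC(=O)C(C)(C)C | intermediate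
38 | CNP0284796.1, 4-{(2R,3R)-3-(hydroxymethyl)-5-[(2R,3R,4S)-4-hydroxy-4-(4-hydroxy-3-methoxybenzyl)-3-(hydroxymethyl)tetrahydrofuran-2-yl]-7-methoxy-2,3-dihydrobenzofuran-2-yl}-2-methoxyphenol | COc1cc(C[C@@]2(O)CO[C@@H](c3cc(OC)c4c(c3)[C@H](CO)[C@H](c3ccc(O)c(OC)c3)O4)[C@H]2CO)ccc1O | target

Total step count: 24. Longest linear sequence: 20 steps (1–5, 7–12, 14–17, 20–24).

Steps most likely to fail

1. Step 11 (key step). What may go wrong: ionisation of the benzylic oxyphosphonium ion, so that part of the material closes through a cation with retention and gives the trans ring, together with E2 loss of Ph3P=O to the stilbene-type alkene. Fallback, setting out from 14 and coming back at 17: the ring C ester is exchanged for a sulfonate, a weaker π-donor, before the cyclisation. Methanolysis of 14 (K2CO3, MeOH) gives the ring C phenol F1, which is sulfonylated at the phenol only (TsCl, K2CO3, acetone) to give the aryl tosylate F2. Hydrogenolysis (H2, 10% Pd/C) frees the ring A phenol in the tosylate precursor F3, and Mitsunobu closure (PPh3, DIAD, toluene) gives the cis-dihydrobenzofuran tosylate F4. Reductive detosylation (Mg, MeOH) gives the ring C phenol F5, and pivaloylation (PivCl, Et3N) returns 17.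

2. Step 14. What may go wrong: slow catalyst turnover and eroded facial or anti/syn selectivity with an electron-rich aldehyde and an ester-bearing imide, and retro-aldol cleavage during desilylation. Fallback, setting out from 18, 19 and 6 and coming back at 25: 19 is coupled to 6 through anhydride 21 to give the (S)-succinyl imide F6. Its Evans syn-aldol reaction with 18 (n-Bu2BOTf, i-Pr2NEt) gives the syn adduct F7, in which C3 already has the required configuration. Oxidation with Dess–Martin periodinane gives the β-keto imide F8, whose C3 centre resists enolisation because of allylic strain. Non-chelating Felkin–Anh reduction (KBEt3H, Et2O, −78 °C) gives the anti adduct F9, and LiBH4 then removes the auxiliary to give 25.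

3. Step 22. What may go wrong: incomplete elimination that stops at an anomeric chloride, or acid-catalysed hydration and oligomerisation of the electron-rich enol ether during isolation, which would also undermine the hydroboration that follows. Fallback, setting out from 31 and coming back at 36: the potassium enolate of 31 (KN(SiMe3)2, THF, −78 °C) is hydroxylated with 2-(phenylsulfonyl)-3-phenyloxaziridine anti to the C3 substituent to give the α-hydroxy lactone F10. Reduction with i-Bu2AlH gives the hydroxy lactol F11, and ionic reduction of the lactol (Et3SiH, BF3·OEt2, CH2Cl2, −78 °C) gives 36.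

Further compounds
F1 | step 11 | 14 with the ring C pivalate cleaved (ring C phenol) | O1CCOC1c1cc(OC)c(OCc2ccccc2)c(c1)[C@H](CO[Si](C)(C)C(C)(C)C)[C@H](O)c1ccc(O)c(OC)c1
F2 | step 11 | ring C aryl tosylate of F1 | O1CCOC1c1cc(OC)c(OCc2ccccc2)c(c1)[C@H](CO[Si](C)(C)C(C)(C)C)[C@H](O)c1ccc(OS(=O)(=O)c2ccc(C)cc2)c(OC)c1
F3 | step 11 | tosylate analogue of 15 (ring A phenol free) | O1CCOC1c1cc(OC)c(O)c(c1)[C@H](CO[Si](C)(C)C(C)(C)C)[C@H](O)c1ccc(OS(=O)(=O)c2ccc(C)cc2)c(OC)c1
F4 | step 11 | tosylate analogue of 17, (2R,3R)-cis-dihydrobenzofuran | O1CCOC1c1cc(OC)c2c(c1)[C@H](CO[Si](C)(C)C(C)(C)C)[C@H](c1ccc(OS(=O)(=O)c3ccc(C)cc3)c(OC)c1)O2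
F5 | step 11 | ring C phenol of the (2R,3R)-cis-dihydrobenzofuran | O1CCOC1c1cc(OC)c2c(c1)[C@H](CO[Si](C)(C)C(C)(C)C)[C@H](c1ccc(O)c(OC)c1)O2
F6 | step 14 | tert-butyl 4-[(4S)-4-benzyl-2-oxooxazolidin-3-yl]-4-oxobutanoate | CC(C)(C)OC(=O)CCC(=O)N1[C@@H](Cc2ccccc2)COC1=O
F7 | step 14 | tert-butyl (3S,4S)-3-[(4S)-4-benzyl-2-oxooxazolidine-3-carbonyl]-4-hydroxy-4-(Ar)butanoate (syn adduct) | O=C(N1[C@@H](Cc2ccccc2)COC1=O)[C@@H](CC(=O)OC(C)(C)C)[C@H](O)c1cc(OC)c2c(c1)[C@H](CO[Si](C)(C)C(C)(C)C)[C@H](c1ccc(OC(=O)C(C)(C)C)c(OC)c1)O2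
F8 | step 14 | tert-butyl (3S)-3-[(4S)-4-benzyl-2-oxooxazolidine-3-carbonyl]-4-oxo-4-(Ar)butanoate (β-keto imide) | O=C(N1[C@@H](Cc2ccccc2)COC1=O)[C@@H](CC(=O)OC(C)(C)C)C(=O)c1cc(OC)c2c(c1)[C@H](CO[Si](C)(C)C(C)(C)C)[C@H](c1ccc(OC(=O)C(C)(C)C)c(OC)c1)O2
F9 | step 14 | tert-butyl (3S,4R)-3-[(4S)-4-benzyl-2-oxooxazolidine-3-carbonyl]-4-hydroxy-4-(Ar)butanoate (anti adduct) | O=C(N1[C@@H](Cc2ccccc2)COC1=O)[C@@H](CC(=O)OC(C)(C)C)[C@@H](O)c1cc(OC)c2c(c1)[C@H](CO[Si](C)(C)C(C)(C)C)[C@H](c1ccc(OC(=O)C(C)(C)C)c(OC)c1)O2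
F10 | step 22 | α-hydroxy lactone from 31, hydroxyl trans to the C3 substituent | O=C1[C@](O)(Cc2ccc(OC(=O)C(C)(C)C)c(OC)c2)[C@H](CO[Si](c2ccccc2)(c2ccccc2)C(C)(C)C)[C@H](c2cc(OC)c3c(c2)[C@H](CO[Si](C)(C)C(C)(C)C)[C@H](c2ccc(OC(=O)C(C)(C)C)c(OC)c2)O3)O1
F11 | step 22 | hydroxy lactol from F10 (both anomers) | OC1[C@](O)(Cc2ccc(OC(=O)C(C)(C)C)c(OC)c2)[C@H](CO[Si](c2ccccc2)(c2ccccc2)C(C)(C)C)[C@H](c2cc(OC)c3c(c2)[C@H](CO[Si](C)(C)C(C)(C)C)[C@H](c2ccc(OC(=O)C(C)(C)C)c(OC)c2)O3)O1
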